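# Proposed synthesis of 3,5-dihydroxy-7,8,3',4',5'-pentamethoxyflavone (15) by carbonylative ketone arylation with CO as C2

## The problem

Target 15 is a flavonol: a 3-hydroxy-4H-chromen-4-one (rings A and C) with a 3,4,5-trimethoxyphenyl group (ring B) at C2, a free hydroxyl at C5 and methoxyls at C7 and C8. It has no stereocentre, so nothing needs to be controlled in space. The difficulty lies in connectivity and in telling seven oxygen substituents apart, since five stay as methyl ethers while O3 and O5 must end free.

Ring A is a 1,2,3,5-tetraoxygenated benzene whose two oxygens ortho to the C4 carbonyl are not equivalent. Closure of ring C through one gives the 7,8-dimethoxy pattern and through the other the 6,7-isomer, and once O5 is free the two patterns can interconvert by ring opening and reclosure in hot strong acid.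

Several groups will not survive rough treatment:
- C6–H lies between two oxygens and is strongly nucleophilic, so electrophilic halogenation or Friedel–Crafts chemistry on the assembled skeleton must be avoided.
- The central 4'-methoxyl of ring B is the most Lewis-acid-labile ether after the peri one.
- The free 3-hydroxy-4-pyranone is sensitive to base and oxidants and should appear late.

The three carbons of ring C must arrive at three different oxidation levels: C4 as a ketone, C3 as an oxygenated carbon, and C2 as an acyl-level carbon. C2 is bonded only to O1, to C3 (the α-carbon of the ring A ketone) and to C1' of ring B. It can therefore be introduced as carbon monoxide between a ketone enolate and an aryl–palladium bond.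

## Retrosynthesis

**15 ⇒ 14 (O–CH3 at C5).** The last bond cut is the methyl–oxygen bond at C5, leading back to the 5-O-methyl flavonol 14. Carrying O5 as a methyl ether is what distinguishes it from the oxygen that becomes O1, and this difference is already present in the purchasable ketone 1. Among the six methoxyls of 14, only the one at C5 sits peri to the C4 carbonyl, so chelation-controlled cleavage can single it out. The forward step must stop after one ether cleavage and spare the central 4'-methoxyl.

**14 ⇒ 10 (O1–C2).** Opening ring C at O1–C2, with formal addition of water across C2=C3, gives the 2-oxygenated 1,3-diketone 10. All three ring C carbons are then at their final oxidation levels, so no later oxidation is needed. The alternative of condensing 2 with an aldehyde and closing the ring oxidatively (Algar–Flynn–Oyamada) tends to divert to five-membered ring closure when the position that becomes C5 is substituted, as it is here. In 10 the future O1 and O3 are both masked as methoxymethyl acetals, so one acid treatment should unmask both and close the ring. Benzyl ethers would also serve, but they have three drawbacks: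
- they add a hydrogenolysis step;
- they require O-benzylation of a base-sensitive ketol;
- they place a migratable benzyl group on an enolate held at 80 °C.

**10 ⇒ 7 + 8 + 9 (C2–C3 and C2–C1').** Both bonds to C2 are cut at once, giving the α-alkoxy ketone 7, the aryl iodide 8 and carbon monoxide 9. Cutting only C2–C3 (acylation of the enolate by a pre-formed ring B carboxylic acid derivative) is the classical neighbour and is held in reserve. The three-component cut takes ring B directly from its commonest commercial form and builds the acyl carbon catalytically. Cutting C3–C4 instead would mean acylating ring A and would give up the regiochemistry stored in 1. The forward reaction must favour carbonylative C-acylation over direct arylation and over O-acylation, on an enolate carbon that carries an oxygen substituent.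

**7 ⇒ 6 ⇒ 3 ⇒ 2 ⇒ 1 (C3–O and protecting groups).** Ketone 7 is the acetal of ketol 6, which comes from silyl enol ether 3 by Rubottom oxidation; 3 comes from the protected ketone 2, and 2 from ketone 1 by acetal formation on the phenol. The methyl group of 1 is the only enolisable position, so enol ether formation has no regiochemical ambiguity. Oxidising the enol ether, not the ketone, keeps electrophilic oxidants away from the electron-rich ring. Ketone 1 already holds the whole substitution pattern of ring A with the correct ortho oxygen free.

## Roads not taken

**Alternative 1: ring A by benzannulation onto a pyranone.**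
- Cut: C4a–C5, so that ring A is made last.
- Forward: pyranone A4 would be metallated at C6 and added to the ketone carbonyl of the squaric acid derivative A3 to give cyclobutenone A2. Heating A2 would open the four-membered ring, and six-electron closure onto pyranone C5 with tautomerisation would give hydroquinone A1. Methylation of the unchelated 8-hydroxyl of A1 and hydrogenolysis would then give 15.
- Merits: O5 is born free and is differentiated from O8 by its hydrogen bond, so no ether has to be cleaved on the pentamethoxy array. In the handling of O5 this road is better than the chosen one.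
- Weak points: neither A3 nor A4 is a stock compound, and each needs several steps. Metallation of a 4-pyranone at C6 competes with nucleophilic ring opening. The hydroquinone A1 is air-sensitive.
- Comparison: the chosen plan offers purchasable ring A and ring B pieces, seven steps in all, and a last step whose selectivity rests on peri chelation.

**Alternative 2: ring C by quinoketene–enamine annulation.**
- Cut: C3–C4 and O1–C2.
- Forward: thermolysis of benzodioxinone A6 would release quinoketene A8. The oxygenated carbon of enamine A7 would attack the ketene carbon, the phenoxide oxygen would close onto the iminium carbon, and loss of the amine would give the 3-benzyloxyflavone A5.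
- Merits: carbon–carbon bond formation and ring closure happen in one step, O1 is fixed by the salicylate oxygen, and neither palladium nor CO is needed. From A5 the end game (debenzylation and cleavage of the C5 methyl ether) is as short as from 10. In convergence this road is at least as good as the chosen one.
- Weak points: A6 needs a carboxyl carbon on ring A, whereas the available ketone 1 carries an acetyl group, so degradation and acetal formation on a hindered salicylic acid add steps. Generating A8 needs high temperature. A7 is a trisubstituted, hydrolytically labile enamine of an α-alkoxy ketone and would form as a mixture of geometric isomers. A8 may also be captured without ring closure, or may dimerise.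
- Comparison: the chosen plan uses three purchasable components, runs at 80 °C, and closes the ring through the long-established diketone cyclodehydration.

**Alternative 3: ring B from a furan and an ethynylchromone.**
- Cut: C1'–C6' and C2'–C3'.
- Forward: [4+2] cycloaddition of furan A11 to the alkyne of chromone A10 would give the oxygen-bridged adduct A12. Acid would open the bridge and aromatise it to the 3'-phenol A9. O-Methylation, debenzylation and cleavage of the C5 methyl ether would follow.
- Merits: the key step is metal-free, and the 3'-oxygen emerges differentiated, which would help only if ring B analogues were wanted.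
- Weak points: this road constructs the one ring that is available ready-made as iodide 8. A11 needs a multi-step preparation. Furan cycloadditions are reversible. The bridge of A12 must open toward the bridgehead remote from the chromone, because opening the other way places the hydroxyl ortho to the chromone and cannot be corrected. A10 itself requires the ring A chemistry of the chosen route plus an alkyne at C2.
- Comparison: apart from avoiding palladium and CO, this road is not better in any respect for this target, and it is several steps longer.

Key step: step 5

Assumption: ketone 1, iodide 8 and carbon monoxide 9 are taken as purchased materials; diketone 10 is racemic at its one sp3 centre, which is destroyed on ring closure.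

## Route

Step 1
Reactants: 1 1-(2-hydroxy-3,4,6-trimethoxyphenyl)ethan-1-one (2'-hydroxy-3',4',6'-trimethoxyacetophenone)
Product: 2 1-[3,4,6-trimethoxy-2-(methoxymethoxy)phenyl]ethan-1-one
Conditions: NaH, MOMCl, DMF, 0 °C to rt
Reagents that add atoms: chloromethyl methyl ether (MOMCl), COCCl
Why: Williamson-type O-alkylation of the sodium phenoxide; full deprotonation with NaH breaks the hydrogen bond to the ketone that makes this hindered phenol sluggish, and the resulting acetal is stable to the strong bases of steps 2 and 5.

Step 2
Reactants: 2 1-[3,4,6-trimethoxy-2-(methoxymethoxy)phenyl]ethan-1-one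
Product: 3 trimethyl({1-[3,4,6-trimethoxy-2-(methoxymethoxy)phenyl]ethenyl}oxy)silane
Conditions: LiN(SiMe3)2, THF, −78 °C; Me3SiCl, −78 to 0 °C; crude product used at once
Reagents that add atoms: chlorotrimethylsilane, C[Si](C)(C)Cl
Why: Deprotonation of the only enolisable position and O-silylation of the lithium enolate (silyl enol ether formation); an amide base with a silyl chloride is chosen over a silyl triflate so that the aryl acetal is not activated.

Step 3
Reactants: 3 trimethyl({1-[3,4,6-trimethoxy-2-(methoxymethoxy)phenyl]ethenyl}oxy)silane
Product: 6 2-hydroxy-1-[3,4,6-trimethoxy-2-(methoxymethoxy)phenyl]ethan-1-one, via silyloxy oxirane 4 (not isolated), via α-silyloxy ketone 5 (not isolated)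
Conditions: mCPBA, NaHCO3, CH2Cl2, −20 to 0 °C; then citric acid, MeOH, rt
Reagents that add atoms: 3-chloroperoxybenzoic acid (mCPBA), O=C(OO)c1cccc(Cl)c1
Why: Rubottom oxidation: the silyl enol ether should be epoxidised much faster than the peracid attacks the aryl ring or the ketone, the silyloxy oxirane opens with 1,4-silyl shift to the α-silyloxy ketone, and mild acidic methanolysis removes the silyl group without touching the aryl acetal.

Step 4
Reactants: 6 2-hydroxy-1-[3,4,6-trimethoxy-2-(methoxymethoxy)phenyl]ethan-1-one
Product: 7 2-(methoxymethoxy)-1-[3,4,6-trimethoxy-2-(methoxymethoxy)phenyl]ethan-1-one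
Conditions: MOMCl, i-Pr2NEt, CH2Cl2, 0 °C to rt
Reagents that add atoms: chloromethyl methyl ether (MOMCl), COCCl
Why: Methoxymethyl ether formation on a primary alcohol with a hindered amine base; the weak base avoids the enolisation, ketol rearrangement and aldol chemistry that alkoxide-mediated alkylation of an α-hydroxy ketone would invite.

Step 5
Reactants: 7 2-(methoxymethoxy)-1-[3,4,6-trimethoxy-2-(methoxymethoxy)phenyl]ethan-1-one; 8 5-iodo-1,2,3-trimethoxybenzene; 9 carbon monoxide
Product: 10 2-(methoxymethoxy)-1-[3,4,6-trimethoxy-2-(methoxymethoxy)phenyl]-3-(3,4,5-trimethoxyphenyl)propane-1,3-dione (racemic, enolisable)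
Conditions: NaN(SiMe3)2 (2.2 equiv), THF, 0 °C; then 8 (1.2 equiv), Pd(dba)2 (5 mol%), Xantphos (6 mol%), CO (1 atm), dioxane, 80 °C; aq. NH4Cl
Reagents that add atoms: none
Why: Three-component carbonylative α-arylation: oxidative addition of 8 to zerovalent palladium gives an aryl complex of divalent palladium, CO inserts to the aroyl complex (forming C2–C1'), the pre-formed sodium enolate of 7 replaces iodide, and reductive elimination forms C2–C3 and returns zerovalent palladium. The closest known reaction type is the palladium-catalysed carbonylative α-arylation of alkyl aryl ketones with aryl iodides to 1,3-diketones; 7 differs from the usual partners only in its α-alkoxy substituent. No ring is closed here. The only new stereocentre, C2 of the diketone, is formed racemic, is enolisable and disappears in step 6, so nothing has to control it. The selectivity needed is carbonylative C-acylation in preference to direct α-arylation, O-acylation and ester or amide formation: the CO atmosphere and the wide-bite-angle chelate Xantphos should make insertion faster than aryl–enolate reductive elimination, both hydroxyls are capped as acetals so that the enolate carbon is the only good nucleophile present, and the hindered silylamide left over is a poor partner for the aroyl complex. The more acidic product is converted at once into its sodium diketonate by the second equivalent of base, which protects it from a second acylation and pulls the coupling forward. The two ortho substituents twist and shield the ring A carbonyl, which should suppress self-condensation of 7, and the acetal oxygen on the enolate carbon can chelate sodium and, unlike a benzyl ether, cannot undergo a [1,2]-Wittig shift at 80 °C.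

Step 6
Reactants: 10 2-(methoxymethoxy)-1-[3,4,6-trimethoxy-2-(methoxymethoxy)phenyl]-3-(3,4,5-trimethoxyphenyl)propane-1,3-dione
Product: 14 3-hydroxy-5,7,8-trimethoxy-2-(3,4,5-trimethoxyphenyl)-4H-chromen-4-one, via free phenol diketone 11 (not isolated), via 2-hydroxyflavanone hemiketal 12 (not isolated), via 3-O-MOM flavone 13 (not isolated)
Conditions: conc. HCl, MeOH, 60 °C
Reagents that add atoms: none
Why: Acid-catalysed acetal cleavage and cyclodehydration (the ring-closing stage of the classical diketone route to flavones): the freed phenol adds to the ring B carbonyl in a 6-exo-trig hemiketalisation, water is lost to give the pyranone, and the second acetal is cleaved in the same medium. Only the oxygen that carried the aryl acetal can close the ring, so O1 is unambiguous and the 7,8-dimethoxy pattern follows; the order of the two acetal cleavages does not affect the outcome.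

Step 7
Reactants: 14 3-hydroxy-5,7,8-trimethoxy-2-(3,4,5-trimethoxyphenyl)-4H-chromen-4-one
Product: 15 3,5-dihydroxy-7,8-dimethoxy-2-(3,4,5-trimethoxyphenyl)-4H-chromen-4-one (3,5-dihydroxy-7,8,3',4',5'-pentamethoxyflavone)
Conditions: BCl3 (3 equiv), CH2Cl2, −78 to 0 °C; then aq. HCl
Reagents that add atoms: none
Why: Chelation-controlled aryl methyl ether cleavage: BCl3 bridges the C4 carbonyl and the peri oxygen in a six-membered chelate and chloride removes that methyl group, while the other five methyl ethers lack this activation at low temperature; the 3-hydroxyl is only converted into a borate that hydrolyses on work-up.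

## Compound list

1 | 1-(2-hydroxy-3,4,6-trimethoxyphenyl)ethan-1-one (2'-hydroxy-3',4',6'-trimethoxyacetophenone) | CC(=O)c1c(O)c(OC)c(OC)cc1OC | starting material
2 | 1-[3,4,6-trimethoxy-2-(methoxymethoxy)phenyl]ethan-1-one | CC(=O)c1c(OCOC)c(OC)c(OC)cc1OC | intermediate
3 | trimethyl({1-[3,4,6-trimethoxy-2-(methoxymethoxy)phenyl]ethenyl}oxy)silane | C=C(O[Si](C)(C)C)c1c(OCOC)c(OC)c(OC)cc1OC | intermediate
4 | trimethyl({2-[3,4,6-trimethoxy-2-(methoxymethoxy)phenyl]oxiran-2-yl}oxy)silane (racemic) | C1OC1(O[Si](C)(C)C)c1c(OCOC)c(OC)c(OC)cc1OC | intermediate (not isolated)
5 | 1-[3,4,6-trimethoxy-2-(methoxymethoxy)phenyl]-2-[(trimethylsilyl)oxy]ethan-1-one | C[Si](C)(C)OCC(=O)c1c(OCOC)c(OC)c(OC)cc1OC | intermediate (not isolated)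
6 | 2-hydroxy-1-[3,4,6-trimethoxy-2-(methoxymethoxy)phenyl]ethan-1-one | OCC(=O)c1c(OCOC)c(OC)c(OC)cc1OC | intermediate
7 | 2-(methoxymethoxy)-1-[3,4,6-trimethoxy-2-(methoxymethoxy)phenyl]ethan-1-one | COCOCC(=O)c1c(OCOC)c(OC)c(OC)cc1OC | intermediate
8 | 5-iodo-1,2,3-trimethoxybenzene | COc1cc(I)cc(OC)c1OC | starting material
9 | carbon monoxide | [C-]#[O+] | starting material
10 | 2-(methoxymethoxy)-1-[3,4,6-trimethoxy-2-(methoxymethoxy)phenyl]-3-(3,4,5-trimethoxyphenyl)propane-1,3-dione (racemic, enolisable) | COCOC(C(=O)c1cc(OC)c(OC)c(OC)c1)C(=O)c1c(OCOC)c(OC)c(OC)cc1OC | intermediate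
11 | 1-(2-hydroxy-3,4,6-trimethoxyphenyl)-2-(methoxymethoxy)-3-(3,4,5-trimethoxyphenyl)propane-1,3-dione (racemic) | COCOC(C(=O)c1cc(OC)c(OC)c(OC)c1)C(=O)c1c(O)c(OC)c(OC)cc1OC | intermediate (not isolated)
12 | 2-hydroxy-5,7,8-trimethoxy-3-(methoxymethoxy)-2-(3,4,5-trimethoxyphenyl)-2,3-dihydro-4H-chromen-4-one (racemic, mixture of diastereomers) | COCOC1C(=O)c2c(OC)cc(OC)c(OC)c2OC1(O)c1cc(OC)c(OC)c(OC)c1 | intermediate (not isolated)
13 | 5,7,8-trimethoxy-3-(methoxymethoxy)-2-(3,4,5-trimethoxyphenyl)-4H-chromen-4-one | COCOc1c(-c2cc(OC)c(OC)c(OC)c2)oc2c(OC)c(OC)cc(OC)c2c1=O | intermediate (not isolated)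
14 | 3-hydroxy-5,7,8-trimethoxy-2-(3,4,5-trimethoxyphenyl)-4H-chromen-4-one | COc1cc(-c2oc3c(OC)c(OC)cc(OC)c3c(=O)c2O)cc(OC)c1OC | intermediate
15 | 3,5-dihydroxy-7,8-dimethoxy-2-(3,4,5-trimethoxyphenyl)-4H-chromen-4-one (3,5-dihydroxy-7,8,3',4',5'-pentamethoxyflavone) | COc1cc(-c2oc3c(OC)c(OC)cc(O)c3c(=O)c2O)cc(OC)c1OC | target

## Step count and risk

Total step count: 7. Longest linear sequence: 7 steps (1 to 15); iodide 8 and carbon monoxide 9 enter at step 5.

**Step 5 (key step).** The aroylpalladium intermediate may be intercepted by something other than the enolate carbon: by the enolate oxygen (enol ester formation) or by the silylamide (amide formation). Slow carbon–carbon reductive elimination at the hindered, oxygen-bearing enolate carbon would also leave the catalyst to deactivate under CO. Fallback: the approach changes from catalytic three-component coupling to a stoichiometric crossed Claisen acylation. It sets out from 7, whose lithium enolate (LiN(SiMe3)2, 2.2 equiv, THF, −78 °C) would be C-aroylated with purchased 3,4,5-trimethoxybenzoyl chloride, and it comes back to the route at 10. C2 then arrives already bonded to ring B and only C2–C3 is formed. This detour makes no new compound (F0).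

**Step 3.** The peracid may oxidise the electron-rich ring or insert into the aryl ketone, and 3-chlorobenzoic acid may protodesilylate the enol ether before epoxidation and return the ketone. Fallback: direct hydroxylation of an enolate with an aprotic oxygen-transfer reagent. It sets out from 2, whose potassium enolate (KN(SiMe3)2, THF, −78 °C) would be treated with 3-phenyl-2-(phenylsulfonyl)oxaziridine, and it comes back at 6, bypassing 3. This detour makes no new compound (F0).

**Step 6.** Methanol may attack the unhindered ring B carbonyl of the diketone and cleave it by a retro-Claisen path before the ring has closed, or the sequence may stall before dehydration. Fallback: unmasking and ring closure are separated and the nucleophilic solvent is removed. It sets out from 10, whose two acetals would be cleaved under aprotic Lewis-acid conditions (ZnBr2, n-PrSH, CH2Cl2, 0 °C) to give 2,3-dihydroxy-5,7,8-trimethoxy-2-(3,4,5-trimethoxyphenyl)-2,3-dihydro-4H-chromen-4-one F1, the ring-closed form of the free hydroxy diketone. Dehydration of F1 with catalytic TsOH in toluene at 80 °C comes back to the route at 14.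

**Step 7.** Ether cleavage may be incomplete or unselective. The 3-hydroxyl ties up the C4 carbonyl as a five-membered borate, which weakens activation of the peri oxygen and invites more reagent and higher temperature, and under those conditions the hindered central 4'-methoxyl starts to cleave. Fallback: the C4 carbonyl is left with a single chelating partner. It sets out from 14, which would be acetylated (Ac2O, pyridine) to 5,7,8-trimethoxy-4-oxo-2-(3,4,5-trimethoxyphenyl)-4H-chromen-3-yl acetate F2. F2 would be demethylated at the peri position with a small excess of BCl3 (CH2Cl2, −78 to −20 °C) to 5-hydroxy-7,8-dimethoxy-4-oxo-2-(3,4,5-trimethoxyphenyl)-4H-chromen-3-yl acetate F3. Methanolysis of F3 (K2CO3, MeOH, rt, under nitrogen) comes back to the route at 15.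

## Further compounds

F0 | step 5 | none | none
F0 | step 3 | none | none
F1 | step 6 | 2,3-dihydroxy-5,7,8-trimethoxy-2-(3,4,5-trimethoxyphenyl)-2,3-dihydro-4H-chromen-4-one (racemic, mixture of diastereomers) | COc1cc(C2(O)Oc3c(OC)c(OC)cc(OC)c3C(=O)C2O)cc(OC)c1OC
F2 | step 7 | 5,7,8-trimethoxy-4-oxo-2-(3,4,5-trimethoxyphenyl)-4H-chromen-3-yl acetate | COc1cc(-c2oc3c(OC)c(OC)cc(OC)c3c(=O)c2OC(C)=O)cc(OC)c1OC
F3 | step 7 | 5-hydroxy-7,8-dimethoxy-4-oxo-2-(3,4,5-trimethoxyphenyl)-4H-chromen-3-yl acetate | COc1cc(-c2oc3c(OC)c(OC)cc(O)c3c(=O)c2OC(C)=O)cc(OC)c1OC
A1 | alternative 1 | 3-(benzyloxy)-5,8-dihydroxy-7-methoxy-2-(3,4,5-trimethoxyphenyl)-4H-chromen-4-one | COc1cc(O)c2c(c1O)oc(-c1cc(OC)c(OC)c(OC)c1)c(OCc1ccccc1)c2=O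
A2 | alternative 1 | 3-(benzyloxy)-6-(1-hydroxy-2-methoxy-4-oxocyclobut-2-en-1-yl)-2-(3,4,5-trimethoxyphenyl)-4H-pyran-4-one (racemic) | COC1=CC(=O)C1(O)c1cc(=O)c(OCc2ccccc2)c(-c2cc(OC)c(OC)c(OC)c2)o1
A3 | alternative 1 | 3-methoxycyclobut-3-ene-1,2-dione | COC1=CC(=O)C1=O
A4 | alternative 1 | 3-(benzyloxy)-2-(3,4,5-trimethoxyphenyl)-4H-pyran-4-one | O=c1ccoc(-c2cc(OC)c(OC)c(OC)c2)c1OCc1ccccc1
A5 | alternative 2 | 3-(benzyloxy)-5,7,8-trimethoxy-2-(3,4,5-trimethoxyphenyl)-4H-chromen-4-one | COc1cc(OC)c2c(=O)c(OCc3ccccc3)c(-c3cc(OC)c(OC)c(OC)c3)oc2c1OC
A6 | alternative 2 | 5,7,8-trimethoxy-2,2-dimethyl-4H-1,3-benzodioxin-4-one | COc1cc(OC)c2c(c1OC)OC(C)(C)OC2=O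
A7 | alternative 2 | 4-[2-(benzyloxy)-1-(3,4,5-trimethoxyphenyl)ethenyl]morpholine (either alkene geometry) | COc1cc(C(=COCc2ccccc2)N2CCOCC2)cc(OC)c1OC
A8 | alternative 2 | 2,3,5-trimethoxy-6-(oxomethylidene)cyclohexa-2,4-dien-1-one | COC1=CC(OC)=C(OC)C(=O)C1=C=O
A9 | alternative 3 | 3-(benzyloxy)-2-(3-hydroxy-4,5-dimethoxyphenyl)-5,7,8-trimethoxy-4H-chromen-4-one | COc1cc(OC)c2c(=O)c(OCc3ccccc3)c(-c3cc(O)c(OC)c(OC)c3)oc2c1OC
A10 | alternative 3 | 3-(benzyloxy)-2-ethynyl-5,7,8-trimethoxy-4H-chromen-4-one | C#Cc1oc2c(OC)c(OC)cc(OC)c2c(=O)c1OCc1ccccc1
A11 | alternative 3 | 3,4-dimethoxyfuran | COc1cocc1OC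
A12 | alternative 3 | 3-(benzyloxy)-2-(5,6-dimethoxy-7-oxabicyclo[2.2.1]hepta-2,5-dien-2-yl)-5,7,8-trimethoxy-4H-chromen-4-one (racemic) | COC1=C(OC)C2OC1C=C2c1oc2c(OC)c(OC)cc(OC)c2c(=O)c1OCc1ccccc1
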